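**Retrosynthetic overview**

1. Labdane numbering is used: ring A = C1–C5 + C10, ring B = C5–C10, side chain C11–C16 on C9, C17 on C8, C18/C19 on C4, C20 on C10. Late disconnections are C12–C13 (B-alkyl Suzuki–Miyaura coupling), C11=C12 (Wittig) and the equatorial C3–Br bond (hydrogen-atom-transfer hydrogenation of a C2=C3 alkenyl bromide made from a C3 ketone). They lead back to a bicyclic keto ester.
2. Key disconnection: the ring-fusion bond C5–C10, shared by rings A and B, is cut together with C8–C9 (retro-Diels–Alder). This opens both rings to an achiral, acyclic trienoate. In the forward sense both rings form in one step, ring A over the tether C1–C4 and ring B as the new cyclohexene.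
3. Enabling feature: on ring B the oxygen-bearing C8 and the carbon-branched C9 (C11) are neighbours, and C10 is β to C11. This is the "ortho" pattern of a 1-oxygenated diene (C5=C6–C7=C8–O) and a β-methyl acrylate (C10=C9–C11). The four ring A atoms C1–C4, with the gem-dimethyl carbon C4 next to C5, are exactly the tether of a 2,8,10-trienoate.
4. The trienoate is assembled from methyl geranate (C1–C3, C9–C11, C20), a prenyl boronate (C4, C5, C18, C19) and pent-4-en-2-ol (C6–C8, C17). The chain end C13–C16 comes from but-2-yn-1-ol.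

Key step: step 6

Remark (assumption): the boron catalyst is taken to bind the trienoate ester in its s-trans form with the usual α-C–H···O contact, as for simple β-substituted acrylates; on this model the (R)-catalyst covers the C9 Si face and leaves the C9 Re/C10 Si face open, which leads to the enantiomer drawn.

**Step 1**
Reactants: 1 methyl geranate, methyl (2E)-3,7-dimethylocta-2,6-dienoate
Product: 3 methyl (2E)-3-methyl-6-oxohex-2-enoate, via ozonide 2 (not isolated)
Conditions: O3 (1 equiv), CH2Cl2, −78 °C; then Me2S, −78 °C to rt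
Reagents that add atoms: ozone, [O-][O+]=O
Why: Ozonolysis with reductive work-up, in which electrophilic ozone attacks the electron-rich C6=C7 alkene far faster than the ester-deactivated C2=C3 alkene, whose E geometry stays untouched.

**Step 2**
Reactants: 3 methyl (2E)-3-methyl-6-oxohex-2-enoate; 4 prenylboronic acid pinacol ester
Product: 6 methyl (2E)-6-hydroxy-3,7,7-trimethylnona-2,8-dienoate (racemic), via pinacol borate 5 (not isolated)
Conditions: toluene, 60 °C; aq. work-up
Reagents that add atoms: none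
Why: Allylboration through a closed six-membered transition state transfers the prenyl group by γ-attack and so builds the gem-dimethyl quaternary carbon beside the carbinol, whose centre is left racemic because step 4 erases it.

**Step 3**
Reactants: 6 methyl (2E)-6-hydroxy-3,7,7-trimethylnona-2,8-dienoate; 7 pent-4-en-2-ol (racemic)
Product: 8 methyl (2E,8E)-6,11-dihydroxy-3,7,7-trimethyldodeca-2,8-dienoate (mixture of diastereomers)
Conditions: 7 (3 equiv), second-generation Hoveyda–Grubbs catalyst (5 mol %), CH2Cl2, 40 °C, argon sparge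
Reagents that add atoms: none
Why: Olefin cross-metathesis between a vinyl group on a quaternary carbon (no homodimerisation) and an excess of an unhindered terminal alkene, where the bulky neighbour enforces the E alkene, the trisubstituted enoate is inert and both carbinol centres are erased in step 4.

**Step 4**
Reactants: 8 methyl (2E,8E)-6,11-dihydroxy-3,7,7-trimethyldodeca-2,8-dienoate
Product: 9 methyl (2E,8E)-3,7,7-trimethyl-6,11-dioxododeca-2,8-dienoate
Conditions: Dess–Martin periodinane (2.5 equiv), NaHCO3, CH2Cl2, 0 °C to rt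
Reagents that add atoms: none
Why: Dess–Martin oxidation converts both secondary alcohols in one operation under buffered, near-neutral conditions, so that the β,γ-unsaturated methyl ketone does not slip into conjugation.

**Step 5**
Reactants: 9 methyl (2E,8E)-3,7,7-trimethyl-6,11-dioxododeca-2,8-dienoate
Product: 10 methyl (2E,8E,10Z)-11-[(tert-butyldimethylsilyl)oxy]-3,7,7-trimethyl-6-oxododeca-2,8,10-trienoate
Conditions: TBSOTf (1.1 equiv), Et3N, CH2Cl2, −78 to −30 °C
Reagents that add atoms: tert-butyldimethylsilyl trifluoromethanesulfonate, CC(C)(C)[Si](C)(C)OS(=O)(=O)C(F)(F)F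
Why: Soft enolisation removes the doubly activated (allylic and α-keto) hydrogen in preference to those of the methyl group, the hindered C6 ketone or the ester, and gives the conjugated silyl dienol ether in the Z form, which avoids allylic strain between the vinyl group and the methyl group.

**Step 6**
Reactants: 10 methyl (2E,8E,10Z)-11-[(tert-butyldimethylsilyl)oxy]-3,7,7-trimethyl-6-oxododeca-2,8,10-trienoate
Product: 11 methyl (1S,2S,4aS,8aR)-2-[(tert-butyldimethylsilyl)oxy]-2,5,5,8a-tetramethyl-6-oxo-1,2,4a,5,6,7,8,8a-octahydronaphthalene-1-carboxylate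
Conditions: (R)-3,3-diphenyl-1-(2-methylphenyl)tetrahydro-1H,3H-pyrrolo[1,2-c][1,3,2]oxazaborole (25 mol %), HN(SO2CF3)2 (20 mol %), CH2Cl2 (0.02 M), −40 to 0 °C
Reagents that add atoms: none
Why: Type 1 intramolecular Diels–Alder reaction of normal electron demand: the cationic boron Lewis acid binds the ester carbonyl and the 1-silyloxy diene C5=C6–C7=C8 adds suprafacially to C10=C9 in one concerted but asynchronous event in which C5–C10 (donor terminus to acceptor β-carbon) runs ahead of C8–C9. The closest known reaction type is the Lewis-acid-catalysed, including oxazaborolidinium-catalysed, cyclisation of 2,8,10-trienoates and 2,8,10-trienals to trans-fused octalins. Ring A closes through C5–C10 as a six-membered carbocycle over the chair-like tether C1–C4 (both π bonds exocyclic to it, closure helped by the C4 gem-dimethyl group), and ring B closes as the new cyclohexene through C5–C10 plus C8–C9. The ester-endo transition state of the E-enoate sets H5 and C20 trans (C5, C10), the E geometry keeps C11 cis to C20 (C9), and the 10Z dienol ether places C17 outside and oxygen inside, so that C17 ends cis to C20 and the oxygen equatorial (C8), a kinetic result that an aldol-type closure would not give. The absolute sense comes from the catalyst, whose aryl group covers the C9 Si face so that the diene bonds to the C9 Re/C10 Si face. The step needs regio-, endo- and chemoselectivity: the tether and the matched "ortho" polarity fix the regiochemistry, Lewis-acid coordination strengthens the endo preference, only the 10Z isomer reaches the s-cis form without an inside methyl group, and attack of C7 on the C3 ketone is barred by the E C5=C6 bond.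

**Step 7**
Reactants: 11 methyl (1S,2S,4aS,8aR)-2-[(tert-butyldimethylsilyl)oxy]-2,5,5,8a-tetramethyl-6-oxo-1,2,4a,5,6,7,8,8a-octahydronaphthalene-1-carboxylate
Product: 12 methyl (1S,2S,4aS,8aR)-2-[(tert-butyldimethylsilyl)oxy]-2,5,5,8a-tetramethyl-6-oxodecahydronaphthalene-1-carboxylate
Conditions: H2 (3 atm), Rh/Al2O3 (5 wt %), EtOAc, rt
Reagents that add atoms: none
Why: Heterogeneous catalytic hydrogenation saturates the cis-disubstituted C6=C7 bond without creating a stereocentre, rhodium being chosen because it has little tendency to cleave the allylic C8–O bond or to reduce the hindered ketone.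

**Step 8**
Reactants: 12 methyl (1S,2S,4aS,8aR)-2-[(tert-butyldimethylsilyl)oxy]-2,5,5,8a-tetramethyl-6-oxodecahydronaphthalene-1-carboxylate
Product: 13 methyl (1S,2S,4aS,8aR)-2-[(tert-butyldimethylsilyl)oxy]-6-hydrazinylidene-2,5,5,8a-tetramethyldecahydronaphthalene-1-carboxylate
Conditions: N2H4·H2O (excess), EtOH, 80 °C
Reagents that add atoms: hydrazine, NN
Why: Hydrazone formation at the C3 ketone, routine for ketones flanked by a quaternary carbon, while the ester between two fully substituted carbons is too shielded for hydrazinolysis.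

**Step 9**
Reactants: 13 methyl (1S,2S,4aS,8aR)-2-[(tert-butyldimethylsilyl)oxy]-6-hydrazinylidene-2,5,5,8a-tetramethyldecahydronaphthalene-1-carboxylate
Product: 14 methyl (1S,2S,4aS,8aR)-6-bromo-2-[(tert-butyldimethylsilyl)oxy]-2,5,5,8a-tetramethyl-1,2,3,4,4a,5,8,8a-octahydronaphthalene-1-carboxylate
Conditions: NBS (2.2 equiv), 2-tert-butyl-1,1,3,3-tetramethylguanidine, CH2Cl2, 0 °C
Reagents that add atoms: N-bromosuccinimide, O=C1CCC(=O)N1Br
Why: Barton vinyl halide synthesis in its bromine variant (oxidation to the diazo compound, bromination, loss of N2 and of the C2 proton), well known for ketones placed between a quaternary carbon and a CH2 group, so that the alkene can only form towards C2.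

**Step 10**
Reactants: 14 methyl (1S,2S,4aS,8aR)-6-bromo-2-[(tert-butyldimethylsilyl)oxy]-2,5,5,8a-tetramethyl-1,2,3,4,4a,5,8,8a-octahydronaphthalene-1-carboxylate
Product: 15 methyl (1S,2S,4aS,6R,8aR)-6-bromo-2-[(tert-butyldimethylsilyl)oxy]-2,5,5,8a-tetramethyldecahydronaphthalene-1-carboxylate
Conditions: Mn(dpm)3 (10 mol %, dpm = dipivaloylmethanate), PhSiH3, t-BuOOH, i-PrOH, rt, argon
Reagents that add atoms: none
Why: Metal-hydride hydrogen-atom-transfer hydrogenation of an alkenyl bromide to the alkyl bromide, in which H adds to C2, the bromine-stabilised C3 radical takes its second hydrogen axially on the face away from the axial C4 and C10 methyl groups, and bromine therefore ends equatorial (3R) without C–Br cleavage.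

**Step 11**
Reactants: 15 methyl (1S,2S,4aS,6R,8aR)-6-bromo-2-[(tert-butyldimethylsilyl)oxy]-2,5,5,8a-tetramethyldecahydronaphthalene-1-carboxylate
Product: 16 (1S,2S,4aS,6R,8aR)-6-bromo-2-[(tert-butyldimethylsilyl)oxy]-2,5,5,8a-tetramethyldecahydronaphthalene-1-carbaldehyde
Conditions: DIBAL-H (1.2 equiv), toluene, −78 °C; MeOH, then aq. work-up
Reagents that add atoms: none
Why: Partial ester reduction with DIBAL-H, where the crowded aluminium hemiacetal persists at low temperature and releases the aldehyde only on work-up, the secondary bromide being inert and the equatorial formyl group the stable C9 epimer.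

**Step 12**
Reactants: 16 (1S,2S,4aS,6R,8aR)-6-bromo-2-[(tert-butyldimethylsilyl)oxy]-2,5,5,8a-tetramethyldecahydronaphthalene-1-carbaldehyde
Product: 17 {[(1S,2S,4aS,6R,8aR)-6-bromo-1-ethenyl-2,5,5,8a-tetramethyldecahydronaphthalen-2-yl]oxy}(tert-butyl)dimethylsilane
Conditions: Ph3PCH3Br, KHMDS, THF, 0 °C; then 16, 0 °C to rt
Reagents that add atoms: methyltriphenylphosphonium bromide, C[P+](c1ccccc1)(c1ccccc1)c1ccccc1.[Br-]
Why: Wittig methylenation with the small, reactive ylide reaches even hindered aldehydes faster than β-elimination of the silyloxy group can start, and leaves the neopentyl-type bromide alone.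

**Step 13**
Reactants: 18 but-2-yn-1-ol
Product: 19 (but-2-yn-1-yloxy)(tert-butyl)dimethylsilane
Conditions: TBSCl, imidazole, CH2Cl2, rt
Reagents that add atoms: tert-butyldimethylsilyl chloride, CC(C)(C)[Si](C)(C)Cl
Why: Standard silylation of a primary alcohol, which removes the acidic proton and enlarges the oxygen-bearing alkyne substituent for the next step.

**Step 14**
Reactants: 19 (but-2-yn-1-yloxy)(tert-butyl)dimethylsilane
Product: 21 tert-butyl{[(2E)-3-iodobut-2-en-1-yl]oxy}dimethylsilane, via alkenylzirconocene chloride 20 (not isolated)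
Conditions: Cp2Zr(H)Cl (1.5 equiv), THF, 45 °C; then I2, 0 °C
Reagents that add atoms: iodine, II; Cp2Zr(H)Cl, [H][Zr](Cl)(C1C=CC=C1)C1C=CC=C1 (zirconium stays only in 20)
Why: Hydrozirconation–iodination, in which syn addition with equilibration places zirconium on the less hindered methyl-bearing carbon and iodinolysis with retention gives the E iodide, with methyl and CH2O cis.

**Step 15**
Reactants: 17 {[(1S,2S,4aS,6R,8aR)-6-bromo-1-ethenyl-2,5,5,8a-tetramethyldecahydronaphthalen-2-yl]oxy}(tert-butyl)dimethylsilane; 21 tert-butyl{[(2E)-3-iodobut-2-en-1-yl]oxy}dimethylsilane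
Product: 23 tert-butyl({(2E)-5-[(1S,2S,4aS,6R,8aR)-6-bromo-2-[(tert-butyldimethylsilyl)oxy]-2,5,5,8a-tetramethyldecahydronaphthalen-1-yl]-3-methylpent-2-en-1-yl}oxy)dimethylsilane, via B-alkyl-9-BBN 22 (not isolated)
Conditions: 9-BBN-H, THF, rt; then 21, Pd(dppf)Cl2 (5 mol %), AsPh3, Cs2CO3, DMF–H2O, rt to 45 °C
Reagents that add atoms: 9-borabicyclo[3.3.1]nonane, B1C2CCCC1CCC2 (boron stays only in 22)
Why: Anti-Markovnikov hydroboration of the only alkene followed by B-alkyl Suzuki–Miyaura coupling forms C12–C13 with retention of the E iodide geometry, and the unactivated secondary bromide does not add oxidatively to zerovalent palladium under these conditions.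

**Step 16**
Reactants: 23 tert-butyl({(2E)-5-[(1S,2S,4aS,6R,8aR)-6-bromo-2-[(tert-butyldimethylsilyl)oxy]-2,5,5,8a-tetramethyldecahydronaphthalen-1-yl]-3-methylpent-2-en-1-yl}oxy)dimethylsilane
Product: 24 (1S,2S,4aS,6R,8aR)-6-bromo-1-[(3E)-5-hydroxy-3-methylpent-3-en-1-yl]-2,5,5,8a-tetramethyldecahydronaphthalen-2-ol (target)
Conditions: Bu4NF, THF, 45 °C
Reagents that add atoms: none
Why: Fluoride desilylation frees both alcohols, and the warm basic medium is tolerated because the equatorial bromide has no antiperiplanar hydrogen for E2 elimination and is neopentyl-like towards substitution.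

**Compound list**

1 | methyl geranate, methyl (2E)-3,7-dimethylocta-2,6-dienoate | COC(=O)/C=C(\C)CCC=C(C)C | starting material
2 | methyl (2E)-5-(5,5-dimethyl-1,2,4-trioxolan-3-yl)-3-methylpent-2-enoate (ozonide) | COC(=O)/C=C(\C)CCC1OOC(C)(C)O1 | intermediate
3 | methyl (2E)-3-methyl-6-oxohex-2-enoate | COC(=O)/C=C(\C)CCC=O | intermediate
4 | 4,4,5,5-tetramethyl-2-(3-methylbut-2-en-1-yl)-1,3,2-dioxaborolane (prenylboronic acid pinacol ester) | CC(C)=CCB1OC(C)(C)C(C)(C)O1 | starting material
5 | methyl (2E)-3,7,7-trimethyl-6-[(4,4,5,5-tetramethyl-1,3,2-dioxaborolan-2-yl)oxy]nona-2,8-dienoate (racemic) | COC(=O)/C=C(\C)CCC(OB1OC(C)(C)C(C)(C)O1)C(C)(C)C=C | intermediate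
6 | methyl (2E)-6-hydroxy-3,7,7-trimethylnona-2,8-dienoate (racemic) | COC(=O)/C=C(\C)CCC(O)C(C)(C)C=C | intermediate
7 | pent-4-en-2-ol (racemic) | CC(O)CC=C | starting material
8 | methyl (2E,8E)-6,11-dihydroxy-3,7,7-trimethyldodeca-2,8-dienoate (diastereomer mixture) | COC(=O)/C=C(\C)CCC(O)C(C)(C)/C=C/CC(C)O | intermediate
9 | methyl (2E,8E)-3,7,7-trimethyl-6,11-dioxododeca-2,8-dienoate | COC(=O)/C=C(\C)CCC(=O)C(C)(C)/C=C/CC(C)=O | intermediate
10 | methyl (2E,8E,10Z)-11-[(tert-butyldimethylsilyl)oxy]-3,7,7-trimethyl-6-oxododeca-2,8,10-trienoate | COC(=O)/C=C(\C)CCC(=O)C(C)(C)/C=C/C=C(/C)O[Si](C)(C)C(C)(C)C | intermediate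
11 | methyl (1S,2S,4aS,8aR)-2-[(tert-butyldimethylsilyl)oxy]-2,5,5,8a-tetramethyl-6-oxo-1,2,4a,5,6,7,8,8a-octahydronaphthalene-1-carboxylate | COC(=O)[C@H]1[C@]2(C)CCC(=O)C(C)(C)[C@H]2C=C[C@]1(C)O[Si](C)(C)C(C)(C)C | intermediate
12 | methyl (1S,2S,4aS,8aR)-2-[(tert-butyldimethylsilyl)oxy]-2,5,5,8a-tetramethyl-6-oxodecahydronaphthalene-1-carboxylate | COC(=O)[C@H]1[C@]2(C)CCC(=O)C(C)(C)[C@H]2CC[C@]1(C)O[Si](C)(C)C(C)(C)C | intermediate
13 | methyl (1S,2S,4aS,8aR)-2-[(tert-butyldimethylsilyl)oxy]-6-hydrazinylidene-2,5,5,8a-tetramethyldecahydronaphthalene-1-carboxylate | COC(=O)[C@H]1[C@]2(C)CCC(=NN)C(C)(C)[C@H]2CC[C@]1(C)O[Si](C)(C)C(C)(C)C | intermediate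
14 | methyl (1S,2S,4aS,8aR)-6-bromo-2-[(tert-butyldimethylsilyl)oxy]-2,5,5,8a-tetramethyl-1,2,3,4,4a,5,8,8a-octahydronaphthalene-1-carboxylate | COC(=O)[C@H]1[C@]2(C)CC=C(Br)C(C)(C)[C@H]2CC[C@]1(C)O[Si](C)(C)C(C)(C)C | intermediate
15 | methyl (1S,2S,4aS,6R,8aR)-6-bromo-2-[(tert-butyldimethylsilyl)oxy]-2,5,5,8a-tetramethyldecahydronaphthalene-1-carboxylate | COC(=O)[C@H]1[C@]2(C)CC[C@@H](Br)C(C)(C)[C@H]2CC[C@]1(C)O[Si](C)(C)C(C)(C)C | intermediate
16 | (1S,2S,4aS,6R,8aR)-6-bromo-2-[(tert-butyldimethylsilyl)oxy]-2,5,5,8a-tetramethyldecahydronaphthalene-1-carbaldehyde | O=C[C@H]1[C@]2(C)CC[C@@H](Br)C(C)(C)[C@H]2CC[C@]1(C)O[Si](C)(C)C(C)(C)C | intermediate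
17 | {[(1S,2S,4aS,6R,8aR)-6-bromo-1-ethenyl-2,5,5,8a-tetramethyldecahydronaphthalen-2-yl]oxy}(tert-butyl)dimethylsilane | C=C[C@H]1[C@]2(C)CC[C@@H](Br)C(C)(C)[C@H]2CC[C@]1(C)O[Si](C)(C)C(C)(C)C | intermediate
18 | but-2-yn-1-ol | CC#CCO | starting material
19 | (but-2-yn-1-yloxy)(tert-butyl)dimethylsilane | CC#CCO[Si](C)(C)C(C)(C)C | intermediate
20 | chlorobis(cyclopentadienyl)[(2E)-4-[(tert-butyldimethylsilyl)oxy]but-2-en-2-yl]zirconium | C/C(=C\CO[Si](C)(C)C(C)(C)C)[Zr](Cl)(C1C=CC=C1)C1C=CC=C1 | intermediate
21 | tert-butyl{[(2E)-3-iodobut-2-en-1-yl]oxy}dimethylsilane | C/C(I)=C\CO[Si](C)(C)C(C)(C)C | intermediate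
22 | 9-{2-[(1S,2S,4aS,6R,8aR)-6-bromo-2-[(tert-butyldimethylsilyl)oxy]-2,5,5,8a-tetramethyldecahydronaphthalen-1-yl]ethyl}-9-borabicyclo[3.3.1]nonane | C1CC2CCCC(C1)B2CC[C@H]3[C@]4(C)CC[C@@H](Br)C(C)(C)[C@H]4CC[C@]3(C)O[Si](C)(C)C(C)(C)C | intermediate
23 | tert-butyl({(2E)-5-[(1S,2S,4aS,6R,8aR)-6-bromo-2-[(tert-butyldimethylsilyl)oxy]-2,5,5,8a-tetramethyldecahydronaphthalen-1-yl]-3-methylpent-2-en-1-yl}oxy)dimethylsilane | C/C(=C\CO[Si](C)(C)C(C)(C)C)CC[C@H]1[C@]2(C)CC[C@@H](Br)C(C)(C)[C@H]2CC[C@]1(C)O[Si](C)(C)C(C)(C)C | intermediate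
24 | (1S,2S,4aS,6R,8aR)-6-bromo-1-[(3E)-5-hydroxy-3-methylpent-3-en-1-yl]-2,5,5,8a-tetramethyldecahydronaphthalen-2-ol | C/C(=C\CO)CC[C@H]1[C@]2(C)CC[C@@H](Br)C(C)(C)[C@H]2CC[C@]1(C)O | target

**Step count**

Total step count: 16.
Longest linear sequence: 14 (steps 1–12, 15, 16).

**Steps most likely to fail**

**Step 6.**
- Facial control may be lost or the reaction may stall. The hindered C3 ketone competes with the ester for the boron Lewis acid. Protodesilylation would release a silyl triflimide that catalyses a racemic background reaction. A stepwise Michael-type path could also scramble C8.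
- The fallback replaces catalyst control by a covalently bound auxiliary and a chelating Lewis acid used in excess. It sets out from 9.
- Me3SnOH in 1,2-dichloroethane cleaves the methyl ester under near-neutral conditions to the dioxo acid F1.
- Its mixed pivalic anhydride is coupled with (R)-4-benzyloxazolidin-2-one (LiCl, Et3N) to give the imide F2.
- TBSOTf/Et3N gives the imide silyl dienol ether F3.
- Me2AlCl in CH2Cl2 at low temperature chelates the two imide carbonyls in the s-cis form. The benzyl group then blocks the C9 Si face, and the intramolecular Diels–Alder reaction gives the imide adduct F4.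
- Mg(OMe)2 in MeOH exchanges the auxiliary for methoxide, and the route is rejoined at 11.

**Step 3.**
- Metathesis at the vinyl group next to the quaternary carbon may be sluggish, so that homodimerisation of 7 and alkene migration take over.
- The fallback builds the C5=C6 bond by carbonyl olefination. It sets out from 6.
- TESCl/imidazole gives the silyl ether F5.
- Lemieux–Johnson cleavage (OsO4 cat., NaIO4, 2,6-lutidine) attacks the vinyl group rather than the electron-poor enoate and gives the neopentyl aldehyde F6.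
- Julia–Kocienski olefination with premetalated 5-{[3-(triethylsilyloxy)butyl]sulfonyl}-1-phenyl-1H-tetrazole (KHMDS, THF, −78 °C) gives the E alkene bis-silyl ether F7.
- HF·pyridine removes both silyl groups, and the route is rejoined at 8.

**Step 10.**
- Hydrogen-atom transfer to the hindered trisubstituted bromoalkene may be slow. Bromine may be lost by over-reduction, or the second hydrogen may be delivered with incomplete facial selectivity.
- The fallback reaches the same C3 radical by halogen abstraction. It sets out from 13.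
- Oxidative bromination of the hydrazone with CuBr2 and t-BuOLi gives the geminal dibromide F8.
- One equivalent of (Me3Si)3SiH with Et3B/air in toluene at low temperature removes one bromine. Hydrogen is again delivered axially, opposite to the C4 and C10 axial methyl groups, and the route is rejoined at 15.

**Further compounds**

F1 | step 6 | (2E,8E)-3,7,7-trimethyl-6,11-dioxododeca-2,8-dienoic acid | OC(=O)/C=C(\C)CCC(=O)C(C)(C)/C=C/CC(C)=O
F2 | step 6 | (4R)-4-benzyl-3-[(2E,8E)-3,7,7-trimethyl-6,11-dioxododeca-2,8-dienoyl]oxazolidin-2-one | O=C(/C=C(\C)CCC(=O)C(C)(C)/C=C/CC(C)=O)N1[C@H](Cc2ccccc2)COC1=O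
F3 | step 6 | (4R)-4-benzyl-3-{(2E,8E,10Z)-11-[(tert-butyldimethylsilyl)oxy]-3,7,7-trimethyl-6-oxododeca-2,8,10-trienoyl}oxazolidin-2-one | O=C(/C=C(\C)CCC(=O)C(C)(C)/C=C/C=C(/C)O[Si](C)(C)C(C)(C)C)N1[C@H](Cc2ccccc2)COC1=O
F4 | step 6 | (4R)-4-benzyl-3-{(1S,2S,4aS,8aR)-2-[(tert-butyldimethylsilyl)oxy]-2,5,5,8a-tetramethyl-6-oxo-1,2,4a,5,6,7,8,8a-octahydronaphthalene-1-carbonyl}oxazolidin-2-one | O=C([C@H]1[C@]2(C)CCC(=O)C(C)(C)[C@H]2C=C[C@]1(C)O[Si](C)(C)C(C)(C)C)N1[C@H](Cc2ccccc2)COC1=O
F5 | step 3 | methyl (2E)-3,7,7-trimethyl-6-[(triethylsilyl)oxy]nona-2,8-dienoate (racemic) | COC(=O)/C=C(\C)CCC(O[Si](CC)(CC)CC)C(C)(C)C=C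
F6 | step 3 | methyl (2E)-3,7,7-trimethyl-8-oxo-6-[(triethylsilyl)oxy]oct-2-enoate (racemic) | COC(=O)/C=C(\C)CCC(O[Si](CC)(CC)CC)C(C)(C)C=O
F7 | step 3 | methyl (2E,8E)-3,7,7-trimethyl-6,11-bis[(triethylsilyl)oxy]dodeca-2,8-dienoate (diastereomer mixture) | COC(=O)/C=C(\C)CCC(O[Si](CC)(CC)CC)C(C)(C)/C=C/CC(C)O[Si](CC)(CC)CC
F8 | step 10 | methyl (1S,2S,4aS,8aR)-6,6-dibromo-2-[(tert-butyldimethylsilyl)oxy]-2,5,5,8a-tetramethyldecahydronaphthalene-1-carboxylate | COC(=O)[C@H]1[C@]2(C)CCC(Br)(Br)C(C)(C)[C@H]2CC[C@]1(C)O[Si](C)(C)C(C)(C)C
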